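**Retrosynthetic overview**
1. C40 polyene: two Wittig reactions on the C10 trienedial, first with the ε-end C15 phosphonium salt, then with the β-end C15 phosphonium salt (as diacetate; the acetates come off in the same pot).
2. Both C15 salts come from mirror-image trans-3-hydroxy-α-ionones (vinyl Grignard, then PPh3·HBr). For the β-end, the ε-type ring is first converted into the 3,4-cis-diol β-ring by hydroxyl-directed epoxidation and base-induced (vinylogous E1cB) epoxide opening.
3. Ring formation (ε-ring first, then the ring that becomes the β-ring): each ring is closed by proton-initiated cation–olefin cyclisation of an acyclic 3-acyloxy pseudoionone isomer (C-1 cation from an isopropenyl terminus, C1–C6 bond, loss of H-4), the same bond logic as lycopene cyclisation. The C-3 ester alone sets C-6.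
4. One acyclic (S)-hydroxy dienone feeds both series: Mitsunobu esterification (inversion) for the ε-series, in situ trifluoroacetylation (retention) for the β-series.
5. The hydroxy dienone comes from (S)-epichlorohydrin: isopropenyl Grignard, acetylide, Zr-catalysed methylalumination/iodination, Heck reaction with methyl vinyl ketone.

Assumption: the SMILES is read as all-E (3S,4R,3′R,6′R)-β,ε-carotene-3,4,3′-triol, and (2E,4E,6E)-2,7-dimethylocta-2,4,6-trienedial is bought.

**Route**

Step 1
Reactants: 1 (S)-epichlorohydrin [(2S)-2-(chloromethyl)oxirane]; 2 isopropenylmagnesium bromide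
Product: 3 (2S)-1-chloro-4-methylpent-4-en-2-ol
Conditions: 2 (1.2 equiv), CuI (10 mol %), THF, −40 → −20 °C; aq. NH4Cl
Reagents that add atoms: isopropenylmagnesium bromide, CC(=C)[Mg]Br
Why: Copper-catalysed Grignard opening of the epoxide (SN2 at the unsubstituted ring carbon) leaves the C–O stereocentre of 1 untouched, so 3 is formed as the single S enantiomer.

Step 2
Reactants: 3 (2S)-1-chloro-4-methylpent-4-en-2-ol; 4 lithium acetylide–ethylenediamine complex
Product: 6 (4S)-2-methylhept-1-en-6-yn-4-ol, via epoxide 5 (not isolated)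
Conditions: 4 (3 equiv), DMSO, 0 °C → rt; aq. NH4Cl
Reagents that add atoms: lithium acetylide–ethylenediamine complex, [Li+].[C-]#C.NCCN
Why: The acetylide first acts as base to close the chlorohydrin to terminal epoxide 5 (intramolecular Williamson etherification, no bond to the stereocentre broken) and then opens it at CH2 (SN2 epoxide opening), so the carbinol keeps its configuration.

Step 3
Reactants: 6 (4S)-2-methylhept-1-en-6-yn-4-ol; 7 trimethylaluminium; 8 iodine
Product: 10 (1E,4S)-1-iodo-2,6-dimethylhepta-1,6-dien-4-ol, via alkenylalane 9 (not isolated)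
Conditions: AlMe3 (3 equiv), ZrCp2Cl2 (25 mol %), CH2Cl2, 0 °C → rt; then I2 (1.3 equiv), THF, −30 → 0 °C; aq. Na2S2O3/NaHCO3
Reagents that add atoms: trimethylaluminium, C[Al](C)C; iodine, II
Why: Negishi zirconium-catalysed methylalumination adds Me and Al syn across the terminal alkyne with Me on the internal carbon, and iodinolysis of the C–Al bond goes with retention, giving only the E trisubstituted iodoalkene; the 1,1-disubstituted alkene is inert and the hydroxyl is masked as its aluminium alkoxide.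

Step 4
Reactants: 10 (1E,4S)-1-iodo-2,6-dimethylhepta-1,6-dien-4-ol; 11 methyl vinyl ketone (but-3-en-2-one)
Product: 12 (3E,5E,8S)-8-hydroxy-6,10-dimethylundeca-3,5,10-trien-2-one
Conditions: 11 (3 equiv), Pd(OAc)2 (5 mol %), Bu4NCl, NaHCO3, DMF, 40 °C
Reagents that add atoms: methyl vinyl ketone, CC(=O)C=C
Why: Heck reaction under Jeffery conditions couples the alkenyl iodide with the electron-poor alkene with retention of the iodide geometry and trans selectivity at the new double bond, giving the E,E-dienone whose carbonyl deactivates C5=C6 towards protonation in the cyclisation.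

Step 5
Reactants: 12 (3E,5E,8S)-8-hydroxy-6,10-dimethylundeca-3,5,10-trien-2-one; 13 chloroacetic acid
Product: 14 (4R,6E,8E)-2,6-dimethyl-10-oxoundeca-1,6,8-trien-4-yl chloroacetate
Conditions: 13 (1.5 equiv), PPh3, DIAD, THF, 0 °C → rt
Reagents that add atoms: chloroacetic acid, OC(=O)CCl
Why: Mitsunobu esterification displaces the activated, unhindered homoallylic hydroxyl by SN2 with clean inversion (S to R), which is the C-3 configuration of the ε-ring, and installs an electron-poor ester.

Step 6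
Reactants: 14 (4R,6E,8E)-2,6-dimethyl-10-oxoundeca-1,6,8-trien-4-yl chloroacetate
Product: 16 (3E)-4-[(1R,4R)-4-hydroxy-2,6,6-trimethylcyclohex-2-en-1-yl]but-3-en-2-one [(3R,6R)-3-hydroxy-α-ionone], via cyclised chloroacetate 15 (not isolated)
Conditions: BF3·OEt2 (3 equiv), CF3CO2H (0.2 equiv), CH2Cl2, −20 → 0 °C; Et3N; then K2CO3, MeOH, 0 °C
Reagents that add atoms: none
Why: Proposed new method: the acid protonates the only alkene not deactivated by the dienone (the 1,1-disubstituted terminus) to the tertiary C-1 cation, which is captured by C-6 of the E-configured C5=C6 bond through a chair in which the C-3 ester is equatorial (an axial ester would clash 1,3 with a C-1 methyl) and C-7 is equatorial, so C-6 forms trans to the C-3 oxygen (6R from 3R), and kinetic loss of H-4 gives the ε-type alkene, while the electron-poor ester resists allylic ionisation and acyloxy participation until it is removed by methanolysis; the closest known reaction is the BF3- or H3PO4-mediated cyclisation of pseudoionone to α-ionone and of pseudoirones to α-irones.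

Step 7
Reactants: 16 (3R,6R)-3-hydroxy-α-ionone; 17 vinylmagnesium bromide
Product: 18 (1R,4R)-4-[(1E)-3-hydroxy-3-methylpenta-1,4-dien-1-yl]-3,5,5-trimethylcyclohex-2-en-1-ol (both epimers at the new carbinol)
Conditions: 17 (3.5 equiv), THF, −20 → 0 °C; aq. NH4Cl
Reagents that add atoms: vinylmagnesium bromide, C=C[Mg]Br
Why: 1,2-Addition of the vinyl Grignard reagent to the enone carbonyl (the vinyl-ionol reaction; excess reagent covers the free hydroxyl) gives the tertiary carbinol as both epimers, a centre that is erased in step 8.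

Step 8
Reactants: 18 (ε-series vinyl carbinol); 19 triphenylphosphine hydrobromide
Product: 20 [(2E,4E)-5-[(1R,4R)-4-hydroxy-2,6,6-trimethylcyclohex-2-en-1-yl]-3-methylpenta-2,4-dien-1-yl]triphenylphosphonium bromide
Conditions: 19 (1.05 equiv), CH2Cl2, 0 °C → rt; crystallise
Reagents that add atoms: triphenylphosphine hydrobromide, [Br-].c1ccccc1[PH+](c1ccccc1)c1ccccc1
Why: PPh3·HBr ionises the tertiary doubly allylic alcohol and PPh3 traps the delocalised cation at its unhindered terminus (SN1′ allylic transposition, the standard C15 Wittig salt synthesis), much faster than the secondary ring allylic alcohol can ionise, so C-3 and C-6 are not touched.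

Step 9
Reactants: 12 (3E,5E,8S)-8-hydroxy-6,10-dimethylundeca-3,5,10-trien-2-one
Product: 23 (3E)-4-[(1S,4S)-4-hydroxy-2,6,6-trimethylcyclohex-2-en-1-yl]but-3-en-2-one [(3S,6S)-3-hydroxy-α-ionone], via trifluoroacetate 21 (not isolated), via cyclised trifluoroacetate 22 (not isolated)
Conditions: (CF3CO)2O (1.05 equiv), CH2Cl2, 0 °C; then BF3·OEt2 (3 equiv), −20 → 0 °C; Et3N; then K2CO3, MeOH, 0 °C
Reagents that add atoms: none
Why: Proposed new method: in situ trifluoroacetylation (retention at the carbinol) is followed by the same proton-initiated cation–olefin cyclisation as in step 6 in the mirror-image series, giving through the same chair the 3,6-trans (3S,6S) ring, the trifluoroacetate (non-participating, slow to ionise, cleaved by methanolysis on work-up) serving only to keep C-3 intact; the closest known reaction is the BF3-mediated pseudoionone to α-ionone cyclisation.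

Step 10
Reactants: 23 (3S,6S)-3-hydroxy-α-ionone; 24 3-chloroperoxybenzoic acid (mCPBA)
Product: 26 (3E)-4-[(3R,4S)-3,4-dihydroxy-2,6,6-trimethylcyclohex-1-en-1-yl]but-3-en-2-one [(3S,4R)-3,4-dihydroxy-β-ionone in carotenoid numbering], via epoxy alcohol 25 (not isolated)
Conditions: mCPBA (1.1 equiv), NaHCO3, CH2Cl2, 0 °C; Me2S; then NaOMe (2 equiv), MeOH, 0 °C → rt
Reagents that add atoms: 3-chloroperoxybenzoic acid, OOC(=O)c1cccc(Cl)c1
Why: Henbest hydroxyl-directed peracid epoxidation puts the oxygen on the face of the 3-OH (also the face opposite the side chain), and methoxide then removes the γ-hydrogen at C-6 so that the dienolate opens the epoxide at C-5 (vinylogous E1cB, as in the α-ionone epoxide to 4-hydroxy-β-ionone isomerisation), leaving the C-4 oxygen cis to 3-OH (4R) and the double bond in the β position.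

Step 11
Reactants: 26 (3S,4R)-3,4-dihydroxy-β-ionone; 17 vinylmagnesium bromide
Product: 27 (1S,2R)-4-[(1E)-3-hydroxy-3-methylpenta-1,4-dien-1-yl]-3,5,5-trimethylcyclohex-3-ene-1,2-diol (both epimers at the new carbinol)
Conditions: 17 (5 equiv), THF, −20 → 0 °C; aq. NH4Cl
Reagents that add atoms: vinylmagnesium bromide, C=C[Mg]Br
Why: 1,2-Addition of the vinyl Grignard reagent to the methyl ketone (two equivalents are spent on the diol) gives the tertiary carbinol as both epimers, erased in step 13.

Step 12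
Reactants: 27 (β-series triol); 28 acetic anhydride
Product: 29 (1S,2R)-4-[(1E)-3-hydroxy-3-methylpenta-1,4-dien-1-yl]-3,5,5-trimethylcyclohex-3-ene-1,2-diyl diacetate
Conditions: 28 (2.5 equiv), pyridine, DMAP (5 mol %), CH2Cl2, 0 °C
Reagents that add atoms: acetic anhydride, CC(=O)OC(C)=O
Why: Acetylation (nucleophilic acyl substitution) takes only the two secondary hydroxyls, which lowers the tendency of the allylic C-4 oxygen to ionise in step 13; the hindered tertiary alcohol stays free.

Step 13
Reactants: 29 (β-series diacetate carbinol); 19 triphenylphosphine hydrobromide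
Product: 30 [(2E,4E)-5-[(3R,4S)-3,4-diacetoxy-2,6,6-trimethylcyclohex-1-en-1-yl]-3-methylpenta-2,4-dien-1-yl]triphenylphosphonium bromide
Conditions: 19 (1.05 equiv), CH2Cl2, 0 °C → rt; crystallise
Reagents that add atoms: triphenylphosphine hydrobromide, [Br-].c1ccccc1[PH+](c1ccccc1)c1ccccc1
Why: SN1′ phosphonium salt formation as in step 8; the allylic acetate flanked by a second acetate does not ionise under PPh3·HBr, so both stereocentres are kept.

Step 14
Reactants: 20 (ε-end C15 phosphonium bromide); 31 (2E,4E,6E)-2,7-dimethylocta-2,4,6-trienedial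
Product: 33 (2E,4E,6E,8E,10E,12E)-13-[(1R,4R)-4-hydroxy-2,6,6-trimethylcyclohex-2-en-1-yl]-2,7,11-trimethyltrideca-2,4,6,8,10,12-hexaenal, via ylide 32 (not isolated)
Conditions: 31 (3 equiv), NaOMe (1.1 equiv), CH2Cl2–MeOH, −10 °C → rt; then heptane, 90 °C (Z → E)
Reagents that add atoms: (2E,4E,6E)-2,7-dimethylocta-2,4,6-trienedial, O=C/C(C)=C/C=C/C=C(C)/C=O
Why: Wittig olefination of the semistabilised ylide with a threefold excess of the symmetrical dialdehyde gives the mono-olefination product, and thermal equilibration turns the Z isomer of the new double bond into the all-E polyenal; no stereocentre is touched.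

Step 15
Reactants: 33 (C25 hydroxy aldehyde); 30 (β-end C15 phosphonium bromide)
Product: 36 (3S,4R,3′R,6′R)-β,ε-carotene-3,4,3′-triol (all-E; CNP0191612.1), via ylide 34 (not isolated), via C40 diacetate 35 (not isolated)
Conditions: 30 (1.2 equiv), NaOMe (5 equiv), CH2Cl2–MeOH, 0 °C → rt, 12 h; then EtOH, 70 °C under N2 (Z → E); crystallise
Reagents that add atoms: β-end phosphonium bromide 30, [Br-].c1ccccc1[P+](c1ccccc1)(c1ccccc1)C/C=C(C)/C=C/C1=C(C)[C@@H](OC(C)=O)[C@@H](OC(C)=O)CC1(C)C
Why: The second Wittig olefination completes the C40 chain, excess methoxide then removes both acetates by transesterification, and heating equilibrates the new double bond to E, giving the all-E triol with its four stereocentres set in steps 1, 5, 6 and 10.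

**Compound list**

1 | (S)-epichlorohydrin, (2S)-2-(chloromethyl)oxirane | ClC[C@@H]1CO1 | starting material
2 | isopropenylmagnesium bromide | CC(=C)[Mg]Br | starting material
3 | (2S)-1-chloro-4-methylpent-4-en-2-ol | C=C(C)C[C@H](O)CCl | intermediate
4 | lithium acetylide–ethylenediamine complex | [Li+].[C-]#C.NCCN | starting material
5 | (2S)-2-(2-methylprop-2-en-1-yl)oxirane | C=C(C)C[C@H]1CO1 | intermediate (not isolated)
6 | (4S)-2-methylhept-1-en-6-yn-4-ol | C=C(C)C[C@H](O)CC#C | intermediate
7 | trimethylaluminium | C[Al](C)C | starting material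
8 | iodine | II | starting material
9 | dimethyl[(1E,4S)-4-(dimethylalumanyloxy)-2,6-dimethylhepta-1,6-dien-1-yl]alumane | C=C(C)C[C@H](O[Al](C)C)C/C(C)=C/[Al](C)C | intermediate (not isolated)
10 | (1E,4S)-1-iodo-2,6-dimethylhepta-1,6-dien-4-ol | C=C(C)C[C@H](O)C/C(C)=C/I | intermediate
11 | methyl vinyl ketone (but-3-en-2-one) | CC(=O)C=C | starting material
12 | (3E,5E,8S)-8-hydroxy-6,10-dimethylundeca-3,5,10-trien-2-one | C=C(C)C[C@H](O)C/C(C)=C/C=C/C(C)=O | intermediate
13 | chloroacetic acid | OC(=O)CCl | starting material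
14 | (4R,6E,8E)-2,6-dimethyl-10-oxoundeca-1,6,8-trien-4-yl chloroacetate | C=C(C)C[C@@H](OC(=O)CCl)C/C(C)=C/C=C/C(C)=O | intermediate
15 | (1R,4R)-3,5,5-trimethyl-4-[(1E)-3-oxobut-1-en-1-yl]cyclohex-2-en-1-yl chloroacetate | CC1=C[C@H](OC(=O)CCl)CC(C)(C)[C@H]1/C=C/C(C)=O | intermediate (not isolated)
16 | (3E)-4-[(1R,4R)-4-hydroxy-2,6,6-trimethylcyclohex-2-en-1-yl]but-3-en-2-one, (3R,6R)-3-hydroxy-α-ionone | CC1=C[C@H](O)CC(C)(C)[C@H]1/C=C/C(C)=O | intermediate
17 | vinylmagnesium bromide | C=C[Mg]Br | starting material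
18 | (1R,4R)-4-[(1E)-3-hydroxy-3-methylpenta-1,4-dien-1-yl]-3,5,5-trimethylcyclohex-2-en-1-ol (side-chain carbinol: both epimers) | CC1=C[C@H](O)CC(C)(C)[C@H]1/C=C/C(C)(O)C=C | intermediate
19 | triphenylphosphine hydrobromide | [Br-].c1ccccc1[PH+](c1ccccc1)c1ccccc1 | starting material
20 | [(2E,4E)-5-[(1R,4R)-4-hydroxy-2,6,6-trimethylcyclohex-2-en-1-yl]-3-methylpenta-2,4-dien-1-yl]triphenylphosphonium bromide | CC1=C[C@H](O)CC(C)(C)[C@H]1/C=C/C(C)=C/C[P+](c1ccccc1)(c1ccccc1)c1ccccc1.[Br-] | intermediate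
21 | (4S,6E,8E)-2,6-dimethyl-10-oxoundeca-1,6,8-trien-4-yl trifluoroacetate | C=C(C)C[C@H](OC(=O)C(F)(F)F)C/C(C)=C/C=C/C(C)=O | intermediate (not isolated)
22 | (1S,4S)-3,5,5-trimethyl-4-[(1E)-3-oxobut-1-en-1-yl]cyclohex-2-en-1-yl trifluoroacetate | CC1=C[C@@H](OC(=O)C(F)(F)F)CC(C)(C)[C@@H]1/C=C/C(C)=O | intermediate (not isolated)
23 | (3E)-4-[(1S,4S)-4-hydroxy-2,6,6-trimethylcyclohex-2-en-1-yl]but-3-en-2-one, (3S,6S)-3-hydroxy-α-ionone | CC1=C[C@@H](O)CC(C)(C)[C@@H]1/C=C/C(C)=O | intermediate
24 | 3-chloroperoxybenzoic acid | OOC(=O)c1cccc(Cl)c1 | starting material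
25 | (3E)-4-[(1R,2S,5S,6S)-5-hydroxy-1,3,3-trimethyl-7-oxabicyclo[4.1.0]heptan-2-yl]but-3-en-2-one, (3S,4S,5R,6S)-4,5-epoxy-3-hydroxy-4,5-dihydro-α-ionone (epoxide cis to OH) | C[C@]12O[C@H]1[C@@H](O)CC(C)(C)[C@@H]2/C=C/C(C)=O | intermediate (not isolated)
26 | (3E)-4-[(3R,4S)-3,4-dihydroxy-2,6,6-trimethylcyclohex-1-en-1-yl]but-3-en-2-one (cis-diol) | CC(=O)/C=C/C1=C(C)[C@@H](O)[C@@H](O)CC1(C)C | intermediate
27 | (1S,2R)-4-[(1E)-3-hydroxy-3-methylpenta-1,4-dien-1-yl]-3,5,5-trimethylcyclohex-3-ene-1,2-diol (side-chain carbinol: both epimers) | C=CC(C)(O)/C=C/C1=C(C)[C@@H](O)[C@@H](O)CC1(C)C | intermediate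
28 | acetic anhydride | CC(=O)OC(C)=O | starting material
29 | (1S,2R)-4-[(1E)-3-hydroxy-3-methylpenta-1,4-dien-1-yl]-3,5,5-trimethylcyclohex-3-ene-1,2-diyl diacetate | C=CC(C)(O)/C=C/C1=C(C)[C@@H](OC(C)=O)[C@@H](OC(C)=O)CC1(C)C | intermediate
30 | [(2E,4E)-5-[(3R,4S)-3,4-diacetoxy-2,6,6-trimethylcyclohex-1-en-1-yl]-3-methylpenta-2,4-dien-1-yl]triphenylphosphonium bromide | [Br-].c1ccccc1[P+](c1ccccc1)(c1ccccc1)C/C=C(C)/C=C/C1=C(C)[C@@H](OC(C)=O)[C@@H](OC(C)=O)CC1(C)C | intermediate
31 | (2E,4E,6E)-2,7-dimethylocta-2,4,6-trienedial | O=C/C(C)=C/C=C/C=C(C)/C=O | starting material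
32 | ylide of 20, [(2E,4E)-5-[(1R,4R)-4-hydroxy-2,6,6-trimethylcyclohex-2-en-1-yl]-3-methylpenta-2,4-dien-1-ylidene]triphenylphosphorane | CC1=C[C@H](O)CC(C)(C)[C@H]1/C=C/C(C)=C/C=P(c1ccccc1)(c1ccccc1)c1ccccc1 | intermediate (not isolated)
33 | (2E,4E,6E,8E,10E,12E)-13-[(1R,4R)-4-hydroxy-2,6,6-trimethylcyclohex-2-en-1-yl]-2,7,11-trimethyltrideca-2,4,6,8,10,12-hexaenal | CC1=C[C@H](O)CC(C)(C)[C@H]1/C=C/C(C)=C/C=C/C(C)=C/C=C/C=C(C)/C=O | intermediate
34 | ylide of 30, [(2E,4E)-5-[(3R,4S)-3,4-diacetoxy-2,6,6-trimethylcyclohex-1-en-1-yl]-3-methylpenta-2,4-dien-1-ylidene]triphenylphosphorane | c1ccccc1P(c1ccccc1)(c1ccccc1)=C/C=C(C)/C=C/C1=C(C)[C@@H](OC(C)=O)[C@@H](OC(C)=O)CC1(C)C | intermediate (not isolated)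
35 | (3S,4R,3′R,6′R)-β,ε-carotene-3,4,3′-triol 3,4-diacetate (all-E) | CC1=C[C@H](O)CC(C)(C)[C@H]1/C=C/C(C)=C/C=C/C(C)=C/C=C/C=C(C)/C=C/C=C(C)/C=C/C1=C(C)[C@@H](OC(C)=O)[C@@H](OC(C)=O)CC1(C)C | intermediate (not isolated)
36 | (3S,4R,3′R,6′R)-β,ε-carotene-3,4,3′-triol (all-E) | CC1=C[C@H](O)CC(C)(C)[C@H]1/C=C/C(C)=C/C=C/C(C)=C/C=C/C=C(C)/C=C/C=C(C)/C=C/C1=C(C)[C@@H](O)[C@@H](O)CC1(C)C | target

**Totals and risks**

Total step count: 15. Longest linear sequence: 10 steps (1–8, 14, 15; the β-series line 1–4, 9–13, 15 is equally long).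

The three steps most likely to fail:

Step 6 (ε-ring closure). The kinetic loss of H-4 may give way to the conjugated alkene isomer, or the allylic ester of 15 may ionise under the acid. The fallback sets out from 14 and replaces proton initiation by metal-cation initiation. Treating 14 with Hg(OTf)2·PhNMe2 in MeNO2 at −20 °C, then aqueous NaCl, adds mercury to the CH2 terminus of the isopropenyl group; the same tertiary C-1 cation closes the ring through the same chair, and the amine-buffered medium removes H-4 with no free strong acid present. This gives (3R,6S)-3-(chloroacetoxy)-16-(chloromercurio)-α-ionone F1. Radical demercuration (Bu3SnH, AIBN, toluene, 60 °C) turns CH2HgCl into the second C-1 methyl and comes back to the route at 15, which is methanolysed to 16 as in step 6.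

Step 8 (phosphonium salt with a free ring allylic alcohol). The ε-ring 3-OH of 18 may ionise or be substituted under PPh3·HBr. The fallback sets out from 16 and builds the salt without Brønsted acid. Horner–Wadsworth–Emmons reaction with triethyl phosphonoacetate (NaH, THF; 9E isomer separated) gives ethyl (2E,4E)-5-[(1R,4R)-4-hydroxy-2,6,6-trimethylcyclohex-2-en-1-yl]-3-methylpenta-2,4-dienoate F2. Reduction with iBu2AlH gives (1R,4R)-4-[(1E,3E)-5-hydroxy-3-methylpenta-1,3-dien-1-yl]-3,5,5-trimethylcyclohex-2-en-1-ol F3. Appel bromination (CBr4, PPh3, CH2Cl2, −20 °C, primary hydroxyl only) gives (1R,4R)-4-[(1E,3E)-5-bromo-3-methylpenta-1,3-dien-1-yl]-3,5,5-trimethylcyclohex-2-en-1-ol F4, which is quaternised by excess PPh3 in the same flask and comes back to the route at 20.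

Step 9 (second ring closure with the in situ trifluoroacetate). If the trifluoroacetate series does not cyclise cleanly, the second cyclisation is dropped and the β-series is taken from the ε-series ketone by inverting C-3 after ring formation. The fallback sets out from 16: Mitsunobu reaction with chloroacetic acid 13 (PPh3, DIAD) gives (3S,6R)-3-(chloroacetoxy)-α-ionone F5, and K2CO3/MeOH gives (3S,6R)-3-hydroxy-α-ionone F6. Hydroxyl-directed epoxidation with VO(acac)2 and tBuOOH, chosen because here the side chain is on the same face as the hydroxyl, gives (3S,4S,5R,6R)-4,5-epoxy-3-hydroxy-4,5-dihydro-α-ionone F7. NaOMe/MeOH opens it as in step 10 and the route is rejoined at 26, where C-6 is no longer a stereocentre.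

**Further compounds**

F1 | step 6 | (3R,6S)-3-(chloroacetoxy)-16-(chloromercurio)-α-ionone: chloroacetate 15 with one C-1 methyl as CH2HgCl (both C-1 epimers) | CC1=C[C@H](OC(=O)CCl)CC(C)(C[Hg]Cl)[C@H]1/C=C/C(C)=O
F2 | step 8 | ethyl (2E,4E)-5-[(1R,4R)-4-hydroxy-2,6,6-trimethylcyclohex-2-en-1-yl]-3-methylpenta-2,4-dienoate | CC1=C[C@H](O)CC(C)(C)[C@H]1/C=C/C(C)=C/C(=O)OCC
F3 | step 8 | (1R,4R)-4-[(1E,3E)-5-hydroxy-3-methylpenta-1,3-dien-1-yl]-3,5,5-trimethylcyclohex-2-en-1-ol | CC1=C[C@H](O)CC(C)(C)[C@H]1/C=C/C(C)=C/CO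
F4 | step 8 | (1R,4R)-4-[(1E,3E)-5-bromo-3-methylpenta-1,3-dien-1-yl]-3,5,5-trimethylcyclohex-2-en-1-ol | CC1=C[C@H](O)CC(C)(C)[C@H]1/C=C/C(C)=C/CBr
F5 | step 9 | (1S,4R)-3,5,5-trimethyl-4-[(1E)-3-oxobut-1-en-1-yl]cyclohex-2-en-1-yl chloroacetate, (3S,6R)-3-(chloroacetoxy)-α-ionone | CC1=C[C@@H](OC(=O)CCl)CC(C)(C)[C@H]1/C=C/C(C)=O
F6 | step 9 | (3E)-4-[(1R,4S)-4-hydroxy-2,6,6-trimethylcyclohex-2-en-1-yl]but-3-en-2-one, (3S,6R)-3-hydroxy-α-ionone | CC1=C[C@@H](O)CC(C)(C)[C@H]1/C=C/C(C)=O
F7 | step 9 | (3E)-4-[(1R,2R,5S,6S)-5-hydroxy-1,3,3-trimethyl-7-oxabicyclo[4.1.0]heptan-2-yl]but-3-en-2-one, (3S,4S,5R,6R)-4,5-epoxy-3-hydroxy-4,5-dihydro-α-ionone | C[C@]12O[C@H]1[C@@H](O)CC(C)(C)[C@H]2/C=C/C(C)=O
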